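**Plan**

- Numbering: spiro[5.5]undecane, ring B = C1–C5, spiro carbon C6, ring A = C7–C11. The retrosynthesis cuts C3–CH3 and C2–Br first (axial methyl addition to an equatorial α-bromo ketone), then the C3–C4 bond of ring B (Claisen-type closure of a sulfonyl carbanion on an ester), then C1=C2 (olefination of a C1 aldehyde), C5–C6 (Michael addition) and C6–C7 of ring A (bromonium cyclization of a β-keto ester).
- Forward: ring A arises first from an open-chain β-keto ester whose ester carbon becomes C1. A Michael addition completes the quaternary C6, ring B is then closed at C3–C4, and the ring B stereocentres are set last.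
- Feature that allows the closure: C6 is a fully substituted carbon carrying both the CH2CH2SO2Ph chain (acidic CH2 = C4) and a Z-acrylate (ester carbon = C3). The Thorpe–Ingold effect at C6 and the cis C1=C2 bond hold C4 next to the C3 carbonyl; afterwards the C1=C2 bond marks C2 as the carbon that takes bromine.
- Stereochemistry: C8 comes from one catalytic event (Shi epoxidation, then SN2 by bromide). C6 is relayed from C8 (Michael addition trans to Br). C2 (equatorial Br by equilibration) and C3 (axial methyl) are relayed from C6 through the ring B chair that has C7 equatorial and C11 axial.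
- Reason for closing ring B as a ketone: Br and OH on ring B are trans-diequatorial in that chair, which diaxial opening of a C2–C3 bromonium ion or epoxide would not give.

Key step: step 10

Remark: the D-fructose-derived Shi ketone is assumed to give the (R)-epoxide of the isopropylidene terminus, as it does with related trisubstituted alkenes.

**Route**

Step 1
Reactants: 1 6-methylhept-5-en-2-one
Product: 2 methyl 7-methyl-3-oxooct-6-enoate
Conditions: NaH, dimethyl carbonate, THF, 65 °C; then AcOH
Reagents that add atoms: dimethyl carbonate, COC(=O)OC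
Why: Claisen-type C-acylation of the methyl-side enolate by dimethyl carbonate, driven to the terminal position by irreversible deprotonation of the β-keto ester formed; no stereocentre arises.

Step 2
Reactants: 2 methyl 7-methyl-3-oxooct-6-enoate
Product: 3 methyl 5-[(2R)-3,3-dimethyloxiran-2-yl]-3-oxopentanoate
Conditions: 1,2:4,5-di-O-isopropylidene-β-D-erythro-2,3-hexodiulo-2,6-pyranose (Shi ketone, 0.3 equiv), KHSO5 (Oxone), K2CO3, Bu4NHSO4, MeCN–CH2(OMe)2–aq. buffer (pH about 9), 0 °C
Reagents that add atoms: potassium peroxymonosulfate, [K+].[O-]S(=O)(=O)OO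
Why: Shi epoxidation, in which the chiral dioxirane should oxidise the electron-rich trisubstituted alkene through a spiro transition state faster than the mostly ketonic β-keto ester; the catalyst sets the (R) epoxide carbon, the only stereocentre made by catalysis.

Step 3
Reactants: 3 methyl 5-[(2R)-3,3-dimethyloxiran-2-yl]-3-oxopentanoate
Product: 4 methyl (6S)-6-bromo-7-hydroxy-7-methyl-3-oxooctanoate
Conditions: Li2NiBr4 (0.4 M in THF), THF, 0 °C; then H2O
Reagents that add atoms: lithium tetrabromonickelate, [Li+].[Li+].[Ni+2].[Br-].[Br-].[Br-].[Br-]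
Why: SN2 opening of the epoxide by soft bromide at the less substituted carbon should give the secondary bromide with inversion (R epoxide to S bromide) and leave the tertiary alcohol as the later leaving group.

Step 4
Reactants: 4 methyl (6S)-6-bromo-7-hydroxy-7-methyl-3-oxooctanoate
Product: 5 methyl (3S)-3-bromo-2,2-dimethyl-6-oxocyclohexane-1-carboxylate (C1 epimers and enol)
Conditions: SnCl4, CH2Cl2, −78 to −20 °C
Reagents that add atoms: none
Why: Lewis-acid ionization of the tertiary C–OH with participation of the neighbouring bromine gives a bromonium ion that the SnCl4-chelated β-keto ester enol opens at the tertiary carbon through a chair with Br equatorial (bromonium-induced carbocyclization ending in C-alkylation of a 1,3-dicarbonyl), so the brominated carbon is never broken and keeps its S configuration, while C1 stays epimerizable until step 5.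

Step 5
Reactants: 5 methyl (3S)-3-bromo-2,2-dimethyl-6-oxocyclohexane-1-carboxylate; 6 phenyl vinyl sulfone
Product: 7 methyl (1S,3S)-3-bromo-2,2-dimethyl-6-oxo-1-[2-(phenylsulfonyl)ethyl]cyclohexane-1-carboxylate
Conditions: Cs2CO3 (0.1 equiv), MeCN, 0 to 23 °C
Reagents that add atoms: none
Why: Base-catalysed Michael addition of the β-keto ester enolate to the vinyl sulfone: in the reactive half-chair with Br equatorial the acceptor should enter axially on the face opposite the pseudoaxial C2 methyl, which places the new chain trans to Br and sets the quaternary (later spiro) carbon under substrate control, and the soft catalytic conditions should keep the enolate from displacing the hindered bromide.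

Step 6
Reactants: 7 methyl (1S,3S)-3-bromo-2,2-dimethyl-6-oxo-1-[2-(phenylsulfonyl)ethyl]cyclohexane-1-carboxylate
Product: 8 methyl (1R,3S)-3-bromo-2,2-dimethyl-6-methylidene-1-[2-(phenylsulfonyl)ethyl]cyclohexane-1-carboxylate
Conditions: Cp2TiMe2, toluene–THF, 65 °C, dark
Reagents that add atoms: dimethyltitanocene, C[Ti](C)(C1C=CC=C1)C1C=CC=C1
Why: Petasis methylenation (titanium methylidene, oxatitanacyclobutane, cycloreversion) is non-basic, so the α-quaternary ketone should be olefinated faster than the hindered ester and without retro-Claisen cleavage or loss of HBr; no stereocentre is touched (the descriptor at C1 changes only by priority).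

Step 7
Reactants: 8 methyl (1R,3S)-3-bromo-2,2-dimethyl-6-methylidene-1-[2-(phenylsulfonyl)ethyl]cyclohexane-1-carboxylate
Product: 9 [(1R,3S)-3-bromo-2,2-dimethyl-6-methylidene-1-[2-(phenylsulfonyl)ethyl]cyclohexyl]methanol
Conditions: i-Bu2AlH, CH2Cl2, −78 to 0 °C; then H2O
Reagents that add atoms: none
Why: Hydride reduction of the ester by i-Bu2AlH to the neopentyl alcohol; the sulfone, the 1,1-disubstituted alkene and the hindered secondary bromide should be inert at low temperature.

Step 8
Reactants: 9 [(1R,3S)-3-bromo-2,2-dimethyl-6-methylidene-1-[2-(phenylsulfonyl)ethyl]cyclohexyl]methanol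
Product: 10 (1R,3S)-3-bromo-2,2-dimethyl-6-methylidene-1-[2-(phenylsulfonyl)ethyl]cyclohexane-1-carbaldehyde
Conditions: Dess–Martin periodinane, CH2Cl2, 23 °C
Reagents that add atoms: none
Why: Dess–Martin oxidation of the primary alcohol should stop at the aldehyde, which has no α-hydrogen and so cannot enolize or epimerize.

Step 9
Reactants: 10 (1R,3S)-3-bromo-2,2-dimethyl-6-methylidene-1-[2-(phenylsulfonyl)ethyl]cyclohexane-1-carbaldehyde
Product: 11 methyl (2Z)-3-[(1R,3S)-3-bromo-2,2-dimethyl-6-methylidene-1-[2-(phenylsulfonyl)ethyl]cyclohexyl]prop-2-enoate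
Conditions: (CF3CH2O)2P(O)CH2CO2Me, KN(SiMe3)2, 18-crown-6, THF, −78 °C
Reagents that add atoms: methyl bis(2,2,2-trifluoroethyl)phosphonoacetate, COC(=O)CP(=O)(OCC(F)(F)F)OCC(F)(F)F
Why: Still–Gennari variant of the Horner–Wadsworth–Emmons olefination, in which fast irreversible collapse of the adduct from the electron-poor phosphonate should give the Z acrylate needed for ring closure; the preformed phosphonate anion is too weak a base to deprotonate the sulfone.

Step 10
Reactants: 11 methyl (2Z)-3-[(1R,3S)-3-bromo-2,2-dimethyl-6-methylidene-1-[2-(phenylsulfonyl)ethyl]cyclohexyl]prop-2-enoate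
Product: 12 (6R,8S)-8-bromo-7,7-dimethyl-11-methylidene-4-(phenylsulfonyl)spiro[5.5]undec-1-en-3-one (C4 epimers)
Conditions: LiN(SiMe3)2 (2.2 equiv), THF, −78 to 0 °C; then 1 M HCl
Reagents that add atoms: none
Why: LiN(SiMe3)2 removes a proton from the CH2 next to the sulfone, the only acidic C–H, and the carbanion adds to the ester carbonyl held beside it by the Z alkene and the fully substituted C6; loss of methoxide and deprotonation of the β-keto sulfone by the second equivalent of base make the C3–C4 bond formation irreversible. The closest known reaction type is the Dieckmann-type (Claisen) cyclization of a sulfone-stabilized carbanion onto an ester. Ring B closes in the 6-exo-trig mode, by attack on the ester C=O with its oxygen outside the new ring. The only new stereocentre, C4 bearing the sulfone, is epimerizable and is erased in step 11, so no stereocontrol is asked of this step. It needs 1,2-acylation over conjugate addition (which would give a four-membered ring), closure over intermolecular condensation (secured by the Thorpe–Ingold effect at C6 and the Z geometry) and survival of the secondary bromide (equatorial Br without an antiperiplanar hydrogen, hindered amide base). The C1=C2 bond carried through the closure marks C2 as the α-carbon that will take bromine, which keeps the two arms of ring B distinct and C6 stereogenic.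

Step 11
Reactants: 12 (6R,8S)-8-bromo-7,7-dimethyl-11-methylidene-4-(phenylsulfonyl)spiro[5.5]undec-1-en-3-one
Product: 13 (6R,8S)-8-bromo-7,7-dimethyl-11-methylidenespiro[5.5]undec-1-en-3-one
Conditions: SmI2, THF–MeOH, −78 °C
Reagents that add atoms: none
Why: Reductive desulfonylation of the β-keto sulfone by single-electron transfer from SmI2 (loss of sulfinate from the ketyl, second electron transfer, protonation of the dienolate at C4) should return the conjugated enone, while the unactivated alkyl bromide is not reduced by SmI2 at −78 °C without a polar additive.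

Step 12
Reactants: 13 (6R,8S)-8-bromo-7,7-dimethyl-11-methylidenespiro[5.5]undec-1-en-3-one
Product: 16 (2R,6R,8S)-2,8-dibromo-7,7-dimethyl-11-methylidenespiro[5.5]undecan-3-one, via triethylsilyl enol ether 14 (not isolated), via axial C2 bromide 15 (not isolated)
Conditions: Et3SiH, RhCl(PPh3)3 (2 mol %), THF, 50 °C; then NBS, THF, −78 °C; then LiBr, MeCN, 23 °C
Reagents that add atoms: N-bromosuccinimide, O=C1CCC(=O)N1Br
Why: Rhodium-catalysed 1,4-hydrosilylation of the enone gives the silyl enol ether regiospecifically towards C2, NBS brominates it at C2, and bromide exchange (SN2 at the α-keto carbon) should equilibrate the epimers to the equatorial bromide because an axial C2–Br is 1,3-diaxial to C11, so C2 is set by thermodynamic control relayed from C6.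

Step 13
Reactants: 16 (2R,6R,8S)-2,8-dibromo-7,7-dimethyl-11-methylidenespiro[5.5]undecan-3-one
Product: 17 (2R,3R,6R,8S)-2,8-dibromo-3,7,7-trimethyl-11-methylidenespiro[5.5]undecan-3-ol
Conditions: MeAl(OAr)2 (Ar = 2,6-di-tert-butyl-4-methylphenyl, 3 equiv), toluene, −78 °C; then MeLi, −78 °C; then 1 M HCl
Reagents that add atoms: methyllithium, [Li]C
Why: Amphiphilic carbonyl methylation: the bulky aluminium Lewis acid binds the carbonyl oxygen from the equatorial side, so MeLi should attack axially and, in the chair that keeps C7 equatorial, the methyl ends axial and the hydroxyl equatorial and trans to the equatorial bromide, an arrangement that cannot close to an epoxide because the diaxial conformer is out of reach.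

**Compound list**

1 | 6-methylhept-5-en-2-one | CC(=O)CCC=C(C)C | starting material
2 | methyl 7-methyl-3-oxooct-6-enoate | COC(=O)CC(=O)CCC=C(C)C | intermediate
3 | methyl 5-[(2R)-3,3-dimethyloxiran-2-yl]-3-oxopentanoate | COC(=O)CC(=O)CC[C@H]1OC1(C)C | intermediate
4 | methyl (6S)-6-bromo-7-hydroxy-7-methyl-3-oxooctanoate | COC(=O)CC(=O)CC[C@H](Br)C(C)(C)O | intermediate
5 | methyl (3S)-3-bromo-2,2-dimethyl-6-oxocyclohexane-1-carboxylate (C1 epimers and enol) | O=C1CC[C@H](Br)C(C)(C)C1C(=O)OC | intermediate
6 | phenyl vinyl sulfone | C=CS(=O)(=O)c1ccccc1 | starting material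
7 | methyl (1S,3S)-3-bromo-2,2-dimethyl-6-oxo-1-[2-(phenylsulfonyl)ethyl]cyclohexane-1-carboxylate | O=C1CC[C@H](Br)C(C)(C)[C@@]1(C(=O)OC)CCS(=O)(=O)c1ccccc1 | intermediate
8 | methyl (1R,3S)-3-bromo-2,2-dimethyl-6-methylidene-1-[2-(phenylsulfonyl)ethyl]cyclohexane-1-carboxylate | C=C1CC[C@H](Br)C(C)(C)[C@@]1(C(=O)OC)CCS(=O)(=O)c1ccccc1 | intermediate
9 | [(1R,3S)-3-bromo-2,2-dimethyl-6-methylidene-1-[2-(phenylsulfonyl)ethyl]cyclohexyl]methanol | C=C1CC[C@H](Br)C(C)(C)[C@@]1(CO)CCS(=O)(=O)c1ccccc1 | intermediate
10 | (1R,3S)-3-bromo-2,2-dimethyl-6-methylidene-1-[2-(phenylsulfonyl)ethyl]cyclohexane-1-carbaldehyde | C=C1CC[C@H](Br)C(C)(C)[C@@]1(C=O)CCS(=O)(=O)c1ccccc1 | intermediate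
11 | methyl (2Z)-3-[(1R,3S)-3-bromo-2,2-dimethyl-6-methylidene-1-[2-(phenylsulfonyl)ethyl]cyclohexyl]prop-2-enoate | C=C1CC[C@H](Br)C(C)(C)[C@@]1(/C=C\C(=O)OC)CCS(=O)(=O)c1ccccc1 | intermediate
12 | (6R,8S)-8-bromo-7,7-dimethyl-11-methylidene-4-(phenylsulfonyl)spiro[5.5]undec-1-en-3-one (C4 epimers) | C=C1CC[C@H](Br)C(C)(C)[C@@]12CC(S(=O)(=O)c3ccccc3)C(=O)C=C2 | intermediate
13 | (6R,8S)-8-bromo-7,7-dimethyl-11-methylidenespiro[5.5]undec-1-en-3-one | C=C1CC[C@H](Br)C(C)(C)[C@@]12CCC(=O)C=C2 | intermediate
14 | {[(6R,8S)-8-bromo-7,7-dimethyl-11-methylidenespiro[5.5]undec-2-en-3-yl]oxy}triethylsilane | C=C1CC[C@H](Br)C(C)(C)[C@@]12CCC(O[Si](CC)(CC)CC)=CC2 | intermediate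
15 | (2S,6R,8S)-2,8-dibromo-7,7-dimethyl-11-methylidenespiro[5.5]undecan-3-one (axial C2 bromide) | C=C1CC[C@H](Br)C(C)(C)[C@@]12CCC(=O)[C@@H](Br)C2 | intermediate
16 | (2R,6R,8S)-2,8-dibromo-7,7-dimethyl-11-methylidenespiro[5.5]undecan-3-one (equatorial C2 bromide) | C=C1CC[C@H](Br)C(C)(C)[C@@]12CCC(=O)[C@H](Br)C2 | intermediate
17 | (2R,3R,6R,8S)-2,8-dibromo-3,7,7-trimethyl-11-methylidenespiro[5.5]undecan-3-ol | C=C1CC[C@H](Br)C(C)(C)[C@@]12CC[C@@](C)(O)[C@H](Br)C2 | target

**Step count and risks**

Total step count: 13. Longest linear sequence: 13 steps (from 1).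

Steps most likely to fail:

Step 13. Methyl may add from the equatorial side (poor facial selectivity), or methyllithium may attack the bromine at C2 or deprotonate C2 instead of adding to the carbonyl. The fallback sets out from 16. Caesium acetate (CsOAc, 18-crown-6, toluene, 23 °C) should displace the activated α-bromide by SN2 with inversion and give the axial acetate (2S,6R,8S)-8-bromo-7,7-dimethyl-11-methylidene-3-oxospiro[5.5]undecan-2-yl acetate F1. Excess MeMgBr (CH2Cl2, −78 °C) should then add anti to the axial C–O bond (Felkin–Anh control, which here coincides with axial attack) and cleave the acetate, giving the cis-diol (2S,3R,6R,8S)-8-bromo-3,7,7-trimethyl-11-methylidenespiro[5.5]undecane-2,3-diol F2. Trimethyl orthoacetate with pyridinium p-toluenesulfonate, then acetyl bromide (CH2Cl2, 0 °C), should open the derived acetoxonium ion at the secondary carbon with a second inversion to give (2R,3R,6R,8S)-2,8-dibromo-3,7,7-trimethyl-11-methylidenespiro[5.5]undecan-3-yl acetate F3. Removal of the tertiary acetate with i-Bu2AlH (CH2Cl2, −78 °C) brings the sequence back to the route at 17.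

Step 4. O-alkylation of the enol, proton loss from the bromonium ion or capture by chloride may compete with C–C bond formation, and bromonium transfer could erode the enantiomeric purity. The fallback sets out from 4. Acid-catalysed cyclodehydration (pyridinium p-toluenesulfonate, toluene, molecular sieves, 80 °C) should give the cyclic vinylogous carbonate methyl (2E)-2-[(5S)-5-bromo-6,6-dimethyloxan-2-ylidene]acetate F4 on purpose. A Petasis–Ferrier-type 1,3 shift of the tertiary carbon from oxygen to carbon (Me2AlCl, CH2Cl2, −78 to 0 °C), which passes through the same bromonium ion paired with an aluminium enolate, then comes back to the route at 5.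

Step 5. The acceptor may add with poor facial selectivity at the enolate carbon, or the enolate may displace the bromide three atoms away (1,3-elimination to a cyclopropane). The fallback sets out from 4 and reverses the order of the two events. Michael addition of the open-chain β-keto ester to 6 (Cs2CO3 cat., MeCN, 0 °C) should give methyl (6S)-6-bromo-7-hydroxy-7-methyl-3-oxo-2-[2-(phenylsulfonyl)ethyl]octanoate F5. Cyclization under the conditions of step 4 (SnCl4, CH2Cl2) should then form ring A and the quaternary carbon together: in the chair transition state the chelated enol holds the ester cis to the enol oxygen, so the sulfonylethyl chain ends axial and trans to the equatorial bromine. This comes back to the route at 7.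

**Further compounds**

F1 | step 13 | (2S,6R,8S)-8-bromo-7,7-dimethyl-11-methylidene-3-oxospiro[5.5]undecan-2-yl acetate | C=C1CC[C@H](Br)C(C)(C)[C@@]12CCC(=O)[C@@H](OC(C)=O)C2
F2 | step 13 | (2S,3R,6R,8S)-8-bromo-3,7,7-trimethyl-11-methylidenespiro[5.5]undecane-2,3-diol | C=C1CC[C@H](Br)C(C)(C)[C@@]12CC[C@@](C)(O)[C@@H](O)C2
F3 | step 13 | (2R,3R,6R,8S)-2,8-dibromo-3,7,7-trimethyl-11-methylidenespiro[5.5]undecan-3-yl acetate | C=C1CC[C@H](Br)C(C)(C)[C@@]12CC[C@@](C)(OC(C)=O)[C@H](Br)C2
F4 | step 4 | methyl (2E)-2-[(5S)-5-bromo-6,6-dimethyloxan-2-ylidene]acetate | COC(=O)/C=C1\CC[C@H](Br)C(C)(C)O1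
F5 | step 5 | methyl (6S)-6-bromo-7-hydroxy-7-methyl-3-oxo-2-[2-(phenylsulfonyl)ethyl]octanoate (C2 epimers) | COC(=O)C(CCS(=O)(=O)c1ccccc1)C(=O)CC[C@H](Br)C(C)(C)O
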